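**Strategy.** The route rests on nitrogen insertion into a carbocycle. The azocane (N4, C5, C6, C7, C2, C18, C19, C20) is grown from the seven-membered ketone ring (C5, C6, C7, C2, C18, C19, C20) of an indoline-fused bicyclo[3.2.2]nonanone by an intramolecular azide Schmidt reaction: an azidopropanoyl arm on bridgehead C20 delivers N4 to the C5 carbonyl and C20 migrates from C5 to N4. One operation expands the ring, forms the N4–C20 and N4–C5 bonds and closes the pyrrolidine; it exploits the aza-quaternary C20 shared by azocane, pyrrolidine and cyclohexane. The precursor, an azido 1,3-diketone, is assembled from isatin by an enantioselective oxindole carboxyl shift, a Dieckmann ring opening, an aza-Michael closure and a bridging alkylation.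

Key step: step 15

Remark on labels: indoline = N1, C2, C7 and the benzo ring; C7 carries CO2Me and the chain C6–C5–N4; pyrrolidine = N4–C3–C14–C15–C20; cyclohexane = C2–C16–C17–C20–C19–C18; C16 carries CO2Me, C15 the OH. CIP descriptors of intermediates use these labels.

Assumption: (R)-TADMAP [3-(1-acetoxy-2,2,2-triphenylethyl)-4-(dimethylamino)pyridine] is taken as the catalyst antipode that gives (S)-8; if the sense of induction is the reverse, the (S)-antipode is used.

Step 1
Reactants: 1 isatin; 2 methyl 5-oxohexanoate
Product: 4 methyl (6E)-5-oxo-6-(2-oxoindolin-3-ylidene)hexanoate, via aldol adduct 3 (not isolated)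
Conditions: Et2NH (0.2 equiv), MeOH, 25 °C; then HCl (4 M in dioxane), AcOH, 50 °C
Reagents that add atoms: none
Why: Amine-catalysed crossed aldol addition of the methyl terminus of the ketone to the C3 ketone of isatin, then acid dehydration (aldol condensation), should give the conjugated E-alkene and already joins C7–C6–C5–C20–C17–C16.

Step 2
Reactants: 4 methyl (6E)-5-oxo-6-(2-oxoindolin-3-ylidene)hexanoate
Product: 5 methyl 5-oxo-6-(2-oxoindolin-3-yl)hexanoate (racemic)
Conditions: H2 (1 atm), Pd/C, EtOAc, 25 °C
Reagents that add atoms: none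
Why: Heterogeneous hydrogenation should saturate only the electron-poor exocyclic alkene; the C7 centre formed here is racemic and is erased in step 4.

Step 3
Reactants: 5 methyl 5-oxo-6-(2-oxoindolin-3-yl)hexanoate
Product: 6 methyl 4-{2-[(2-oxoindolin-3-yl)methyl]-1,3-dioxolan-2-yl}butanoate (racemic)
Conditions: 1,2-bis(trimethylsilyloxy)ethane, TMSOTf (5 mol%), CH2Cl2, −78 to −20 °C
Reagents that add atoms: 1,2-bis(trimethylsilyloxy)ethane, C[Si](C)(C)OCCO[Si](C)(C)C
Why: Silyl-triflate-catalysed ketalisation masks the C5 ketone without ester exchange, so that C16 is the only enolisable position in step 6.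

Step 4
Reactants: 6 methyl 4-{2-[(2-oxoindolin-3-yl)methyl]-1,3-dioxolan-2-yl}butanoate
Product: 7 methyl 2-[(methoxycarbonyl)oxy]-3-{[2-(4-methoxy-4-oxobutyl)-1,3-dioxolan-2-yl]methyl}indole-1-carboxylate
Conditions: ClCO2Me (2.4 equiv), Et3N (3 equiv), THF, 0 °C
Reagents that add atoms: methyl chloroformate, COC(=O)Cl
Why: N-acylation followed by O-acylation of the oxindole enolate (no acyl-transfer catalyst present) should give the achiral indolyl enol carbonate and installs the N1 carbamate of the target.

Step 5
Reactants: 7 indolyl enol carbonate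
Product: 8 dimethyl (3S)-3-{[2-(4-methoxy-4-oxobutyl)-1,3-dioxolan-2-yl]methyl}-2-oxoindoline-1,3-dicarboxylate
Conditions: (R)-TADMAP (5 mol%), tert-amyl alcohol, 0 to 25 °C
Reagents that add atoms: none
Why: Enantioselective Steglich-type O-to-C carboxyl shift through a chiral acylpyridinium–enolate ion pair should set quaternary C7 (S), with the catalyst shielding one face of the oxindole enolate.

Step 6
Reactants: 8 quaternary N-methoxycarbonyl oxindole
Product: 9 dimethyl (7S)-8-hydroxy-7-{2-[(methoxycarbonyl)amino]phenyl}-1,4-dioxaspiro[4.6]undec-8-ene-7,9-dicarboxylate (seven-membered β-keto ester, enol form)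
Conditions: NaN(SiMe3)2 (1.2 equiv), THF (0.01 M), −78 to 0 °C; aqueous NH4Cl
Reagents that add atoms: none
Why: Dieckmann-type condensation in which the C16 ester enolate (the only enolisable site) attacks the imide carbonyl C2, more electrophilic than the methyl esters, opens the oxindole, closes the seven-membered ring and frees N1 as its carbamate; the stabilised β-keto ester enolate drives it.

Step 7
Reactants: 9 seven-membered β-keto ester
Product: 10 dimethyl (7S)-7-{2-[(methoxycarbonyl)amino]phenyl}-8-(trifluoromethylsulfonyloxy)-1,4-dioxaspiro[4.6]undec-8-ene-7,9-dicarboxylate (enol triflate)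
Conditions: NaH (1.0 equiv), PhNTf2 (1.1 equiv), THF, 0 to 25 °C
Reagents that add atoms: N-phenylbis(trifluoromethanesulfonimide), O=S(=O)(N(c1ccccc1)S(=O)(=O)C(F)(F)F)C(F)(F)F
Why: One equivalent of base removes only the far more acidic β-keto ester proton, so O-triflation of the enolate should leave the carbamate N–H untouched.

Step 8
Reactants: 10 enol triflate
Product: 11 dimethyl (7R)-8-ethenyl-7-{2-[(methoxycarbonyl)amino]phenyl}-1,4-dioxaspiro[4.6]undec-8-ene-7,9-dicarboxylate (same spatial arrangement at C7 as 10)
Conditions: tributyl(vinyl)stannane (1.5 equiv), Pd(PPh3)4 (5 mol%), LiCl (3 equiv), THF, 65 °C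
Reagents that add atoms: tributyl(vinyl)stannane, C=C[Sn](CCCC)(CCCC)CCCC
Why: Stille coupling of the activated vinyl triflate under neutral conditions puts the two-carbon unit C18=C19 on C2 without triggering addition of the carbamate.

Step 9
Reactants: 11 vinyl dienoate
Product: 12 cis-fused N-methoxycarbonyl cyclohepta[b]indoline ketal (2R,7S,16R): C2 bears vinyl, C7 and C16 bear CO2Me, C5 is the dioxolane
Conditions: KOt-Bu (0.2 equiv), THF, 0 to 25 °C
Reagents that add atoms: none
Why: Intramolecular aza-Michael addition (5-exo-trig) of the carbamate anion to C2 of the enoate; N1 arrives from the face of the aryl group on C7 and the seven-membered ring tying C16 to C6 forces a cis ring fusion, so vinyl ends cis to the C7 ester (2R), while the base-epimerisable C16 should settle as the 16R epimer with its ester pseudo-equatorial and anti to the C2–C7 bond.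

Step 10
Reactants: 12 vinyl indoline ketal
Product: 14 C19 primary alcohol (2-hydroxyethyl on C2), via B-alkyl-9-BBN adduct 13 (not isolated)
Conditions: 9-BBN (2 equiv), THF, 0 to 50 °C; then aqueous NaOH, H2O2, 0 °C
Reagents that add atoms: 9-borabicyclo[3.3.1]nonane, B1C2CCCC1CCC2 (boron of 13); hydrogen peroxide, OO (oxygen of 14)
Why: Anti-Markovnikov hydroboration–oxidation of the only alkene places oxygen on terminal C19; esters, carbamate and ketal are inert to the hindered borane.

Step 11
Reactants: 14 C19 primary alcohol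
Product: 15 C19 primary bromide
Conditions: CBr4, PPh3, CH2Cl2, 0 °C
Reagents that add atoms: carbon tetrabromide, BrC(Br)(Br)Br
Why: Appel reaction converts the unhindered primary alcohol into the bromide needed for ring closure under neutral conditions.

Step 12
Reactants: 15 bromo ketal
Product: 16 bromo ketone (C5 ketone unveiled)
Conditions: HCl (2 M aqueous), THF, 25 °C
Reagents that add atoms: water, O
Why: Acid hydrolysis of the dioxolane; N1–C2 cannot ionise to a stabilised cation and the alkyl bromide is stable to aqueous acid.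

Step 13
Reactants: 16 bromo ketone; 17 3-azidopropanoic acid
Product: 19 azido 1,3-diketone (C20 carries the 3-azidopropanoyl group; enolised), via 3-azidopropanoyl chloride 18 (not isolated)
Conditions: 17, (COCl)2, DMF (cat.), CH2Cl2, 0 to 25 °C, concentrate; then 16, MgBr2·OEt2 (2.5 equiv), i-Pr2NEt (3 equiv), CH2Cl2, 25 °C
Reagents that add atoms: oxalyl chloride, ClC(=O)C(=O)Cl (chlorine of 18)
Why: Soft-enolisation C-acylation (magnesium enolate, amine base) should acylate the less hindered α-carbon C20 rather than neopentyl C6, and the magnesium diketonate product resists loss of azide.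

Step 14
Reactants: 19 azido 1,3-diketone
Product: 20 indoline-fused bicyclo[3.2.2]nonanone azide (2R,7S,16R,20S): bridgeheads C2 and C20, C5 ketone, C20 bears C(=O)CH2CH2N3
Conditions: NaH (1.0 equiv), DMF (0.01 M), 0 to 40 °C
Reagents that add atoms: none
Why: Intramolecular C-alkylation of the diketone enolate by the C19 bromide (6-exo-tet) closes the cyclohexane and makes C20 quaternary; its configuration is dictated by the bridge, and exactly one equivalent of base leaves none to eliminate azide.

Step 15
Reactants: 20 bicyclic azido diketone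
Product: 22 keto lactam (2R,7S,16R,20R; 5,15-dioxo pentacycle), via aminodiazonium alkoxide 21 (not isolated)
Conditions: TfOH (3 equiv), CH2Cl2, 0 to 25 °C
Reagents that add atoms: none
Why: Triflic acid activates the C5 ketone, the tethered azide nitrogen N4 adds to give the six-membered aminodiazonium alkoxide 21, and the C5–C20 bond, antiperiplanar to the departing N2, shifts from C5 to N4 with loss of dinitrogen to leave the C5 lactam. The closest known reaction type is the intramolecular Schmidt reaction of alkyl azides with ketones. The azocane arises by one-atom ring expansion (N4 inserted into the C5–C20 bond of the cycloheptanone ring C5–C6–C7–C2–C18–C19–C20), and the pyrrolidine closes in the same 1,2-shift through the new N4–C20 bond, the azide having first added to the carbonyl in a 6-exo-trig sense. No new stereocentre is created: bridgehead C20 migrates with retention, so the configuration fixed in step 14 becomes that of the aza-quaternary centre. The step needs attack at C5 rather than C15 and migration of C20 rather than C6; ring size secures the first (C15 would require a four-membered azidohydrin), and the second follows from the chair-like azidohydrin, whose equatorial diazonium group is anti to the ring bond C5–C20, and from the higher migratory aptitude of the fully substituted carbon.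

Step 16
Reactants: 22 keto lactam
Product: 23 hydroxy lactam (2R,7S,15R,16R,20R)
Conditions: (S)-2-methyl-CBS-oxazaborolidine (0.2 equiv), BH3·SMe2 (1.0 equiv), THF, −20 °C; MeOH quench
Reagents that add atoms: none
Why: Corey–Bakshi–Shibata reduction under reagent control: with quaternary C20 as the large and C14 as the small substituent, the (S)-catalyst should deliver hydride to give the 15R alcohol; lactam, esters and carbamate are not reduced at this temperature.

Step 17
Reactants: 23 hydroxy lactam
Product: 24 target, CNP0144467.2 (2R,7S,15R,16R,20R)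
Conditions: Zn(OAc)2 (10 mol%), (EtO)3SiH (4 equiv), THF, 40 °C; then NH4F, MeOH
Reagents that add atoms: none
Why: Zinc-catalysed hydrosilylation reduces the tertiary lactam carbonyl C5 to CH2 in preference to methyl esters and the carbamate; the transient silyl ether at O15 is cleaved by fluoride on work-up.

**Compound list**

1 | isatin | O=C1Nc2ccccc2C1=O | starting material
2 | methyl 5-oxohexanoate | CC(=O)CCCC(=O)OC | starting material
3 | methyl 6-(3-hydroxy-2-oxoindolin-3-yl)-5-oxohexanoate (racemic aldol adduct) | COC(=O)CCCC(=O)CC1(O)C(=O)Nc2ccccc21 | intermediate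
4 | methyl (6E)-5-oxo-6-(2-oxoindolin-3-ylidene)hexanoate | COC(=O)CCCC(=O)/C=C1/C(=O)Nc2ccccc21 | intermediate
5 | methyl 5-oxo-6-(2-oxoindolin-3-yl)hexanoate (racemic) | COC(=O)CCCC(=O)CC1C(=O)Nc2ccccc21 | intermediate
6 | methyl 4-{2-[(2-oxoindolin-3-yl)methyl]-1,3-dioxolan-2-yl}butanoate (racemic) | COC(=O)CCCC1(CC2C(=O)Nc3ccccc32)OCCO1 | intermediate
7 | methyl 2-[(methoxycarbonyl)oxy]-3-{[2-(4-methoxy-4-oxobutyl)-1,3-dioxolan-2-yl]methyl}indole-1-carboxylate | COC(=O)Oc1c(CC2(CCCC(=O)OC)OCCO2)c2ccccc2n1C(=O)OC | intermediate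
8 | dimethyl (3S)-3-{[2-(4-methoxy-4-oxobutyl)-1,3-dioxolan-2-yl]methyl}-2-oxoindoline-1,3-dicarboxylate | O=C1N(C(=O)OC)c2ccccc2[C@@]1(C(=O)OC)CC1(CCCC(=O)OC)OCCO1 | intermediate
9 | dimethyl (7S)-8-hydroxy-7-{2-[(methoxycarbonyl)amino]phenyl}-1,4-dioxaspiro[4.6]undec-8-ene-7,9-dicarboxylate | COC(=O)Nc1ccccc1[C@@]2(C(=O)OC)CC3(CCC(C(=O)OC)=C2O)OCCO3 | intermediate
10 | dimethyl (7S)-7-{2-[(methoxycarbonyl)amino]phenyl}-8-(trifluoromethylsulfonyloxy)-1,4-dioxaspiro[4.6]undec-8-ene-7,9-dicarboxylate | COC(=O)Nc1ccccc1[C@@]2(C(=O)OC)CC3(CCC(C(=O)OC)=C2OS(=O)(=O)C(F)(F)F)OCCO3 | intermediate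
11 | dimethyl (7R)-8-ethenyl-7-{2-[(methoxycarbonyl)amino]phenyl}-1,4-dioxaspiro[4.6]undec-8-ene-7,9-dicarboxylate | COC(=O)Nc1ccccc1[C@@]2(C(=O)OC)CC3(CCC(C(=O)OC)=C2C=C)OCCO3 | intermediate
12 | cis-fused N-methoxycarbonyl cyclohepta[b]indoline ketal, C2 vinyl, C7 and C16 CO2Me (2R,7S,16R) | COC(=O)[C@@H]1CCC2(OCCO2)C[C@]3(C(=O)OC)c4ccccc4N(C(=O)OC)[C@]13C=C | intermediate
13 | B-alkyl-9-BBN adduct of 12 (boron on C19) | COC(=O)[C@@H]1CCC2(OCCO2)C[C@]3(C(=O)OC)c4ccccc4N(C(=O)OC)[C@]13CCB1C2CCCC1CCC2 | intermediate
14 | C19 primary alcohol (2R,7S,16R) | COC(=O)[C@@H]1CCC2(OCCO2)C[C@]3(C(=O)OC)c4ccccc4N(C(=O)OC)[C@]13CCO | intermediate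
15 | C19 primary bromide, C5 ketal (2R,7S,16R) | COC(=O)[C@@H]1CCC2(OCCO2)C[C@]3(C(=O)OC)c4ccccc4N(C(=O)OC)[C@]13CCBr | intermediate
16 | bromo ketone, C5 ketone (2R,7S,16R) | COC(=O)[C@@H]1CCC(=O)C[C@]2(C(=O)OC)c3ccccc3N(C(=O)OC)[C@]12CCBr | intermediate
17 | 3-azidopropanoic acid | OC(=O)CCN=[N+]=[N-] | starting material
18 | 3-azidopropanoyl chloride | ClC(=O)CCN=[N+]=[N-] | intermediate
19 | azido 1,3-diketone, C20 acylated and enolisable (2R,7S,16R; C20 undefined) | COC(=O)[C@@H]1CC(C(=O)CCN=[N+]=[N-])C(=O)C[C@]2(C(=O)OC)c3ccccc3N(C(=O)OC)[C@]12CCBr | intermediate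
20 | indoline-fused bicyclo[3.2.2]nonanone azide (2R,7S,16R,20S) | COC(=O)[C@@H]1C[C@@]2(C(=O)CCN=[N+]=[N-])CC[C@@]13N(C(=O)OC)c1ccccc1[C@@]3(C(=O)OC)CC2=O | intermediate
21 | aminodiazonium alkoxide (azidohydrin zwitterion at C5) | COC(=O)[C@@H]1C[C@@]23CC[C@@]14N(C(=O)OC)c1ccccc1[C@@]4(C(=O)OC)CC2([O-])N(CCC3=O)[N+]#N | intermediate
22 | keto lactam, C5 lactam and C15 ketone (2R,7S,16R,20R) | COC(=O)[C@@H]1C[C@@]23CC[C@@]14N(C(=O)OC)c1ccccc1[C@@]4(C(=O)OC)CC(=O)N2CCC3=O | intermediate
23 | hydroxy lactam (2R,7S,15R,16R,20R) | COC(=O)[C@@H]1C[C@@]23CC[C@@]14N(C(=O)OC)c1ccccc1[C@@]4(C(=O)OC)CC(=O)N2CC[C@H]3O | intermediate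
24 | CNP0144467.2 (2R,7S,15R,16R,20R) | COC(=O)[C@@H]1C[C@@]23CC[C@@]14N(C(=O)OC)c1ccccc1[C@@]4(C(=O)OC)CCN2CC[C@H]3O | target

**Summary**

Total step count: 17. Longest linear sequence: 17 steps (1 and 2 to 24); 17 enters at step 13.

Steps most likely to fail:

1. Step 9. The aza-Michael addition is reversible and creates a fully substituted carbon next to quaternary C7, so the equilibrium may stay on the side of the open dienoate, and C16 may settle as the unwanted epimer. Fallback: from 11, an irreversible radical closure replaces the polar one. Photocatalytic proton-coupled electron transfer ([Ir(dF(CF3)ppy)2(bpy)]PF6, NBu4[(BuO)2PO2], thiophenol, blue light, CH2Cl2) should turn the N-aryl carbamate into an amidyl radical that cyclises 5-exo onto C2; the resulting C16 radical is quenched by hydrogen-atom transfer from the thiol. The route is rejoined at 12 with no new compound.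

2. Step 15. The acyl-substituted C20 may migrate too slowly, which would allow shift of the methylene carbon C6 or decomposition of the azide before it adds to the hindered ketone. Fallback: from 20, the order of redox events is changed so that the migrating carbon is alkyl-substituted. Reduction of the exocyclic ketone with (S)-2-methyl-CBS-oxazaborolidine and BH3·SMe2 (the hindered ring ketone should survive) gives the azido hydroxy ketone F1. TBSOTf and 2,6-lutidine give the silyl ether F2. Ring expansion of F2 (TfOH or TiCl4, CH2Cl2) gives the silyloxy lactam F3. Bu4NF in THF then returns the route at 23.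

3. Step 5. Enantiofacial discrimination in the carboxyl transfer may be poor with the small methyl carbonate, giving 8 of low enantiomeric purity. Fallback: the C7 centre is set by C-alkylation instead of acyl transfer, starting from 2. Br2 in MeOH at 0 °C should brominate the methyl group to give methyl 6-bromo-5-oxohexanoate F4. Commercial oxindole is converted by ClCO2Me/Et3N and then DMAP into dimethyl 2-oxoindoline-1,3-dicarboxylate F5. Alkylation of F5 with F4 under chiral phase-transfer catalysis (N-(9-anthracenylmethyl)cinchonidinium bromide, solid K2CO3, toluene, −20 °C) should give the quaternary keto oxindole F6. Ketalisation as in step 3 returns the route at 8.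

Further compounds

F0 | step 9 | none | none
F1 | step 15 | azido hydroxy ketone, 15R alcohol of 20 | COC(=O)[C@@H]1C[C@@]2([C@H](O)CCN=[N+]=[N-])CC[C@@]13N(C(=O)OC)c1ccccc1[C@@]3(C(=O)OC)CC2=O
F2 | step 15 | tert-butyldimethylsilyl ether of F1 | COC(=O)[C@@H]1C[C@@]2([C@H](O[Si](C)(C)C(C)(C)C)CCN=[N+]=[N-])CC[C@@]13N(C(=O)OC)c1ccccc1[C@@]3(C(=O)OC)CC2=O
F3 | step 15 | silyloxy lactam, 15-O-TBS ether of 23 | COC(=O)[C@@H]1C[C@@]23CC[C@@]14N(C(=O)OC)c1ccccc1[C@@]4(C(=O)OC)CC(=O)N2CC[C@H]3O[Si](C)(C)C(C)(C)C
F4 | step 5 | methyl 6-bromo-5-oxohexanoate | COC(=O)CCCC(=O)CBr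
F5 | step 5 | dimethyl 2-oxoindoline-1,3-dicarboxylate | COC(=O)C1C(=O)N(C(=O)OC)c2ccccc21
F6 | step 5 | dimethyl (3S)-3-(6-methoxy-2,6-dioxohexyl)-2-oxoindoline-1,3-dicarboxylate | O=C1N(C(=O)OC)c2ccccc2[C@@]1(C(=O)OC)CC(=O)CCCC(=O)OC
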